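Remark: the SMILES is read as epigallocatechin 3‑O‑gallate‑(4β→8)‑catechin. Flavan numbering is used (upper unit rings A/C/B, galloyl ring G, lower unit rings D/F/E). The open‑chain precursors are numbered as propanes, so the carbon that becomes C3 is "2S" in 7 and 9 and "3R" in the flavans without any change in space.

## The problem

- The target 14 is two flavan units joined by one bond from the sp3 carbon C4 of ring C to the aromatic carbon C8 of ring D.
- The upper unit has three contiguous stereocentres on ring C (2R,3R,4R): 2‑aryl and 3‑acyloxy are cis, and the 4‑aryl group is trans to both. The lower unit (2R,3S) is (+)‑catechin 10 itself.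
- C4 is the crux. It is a CH bearing two phloroglucinol‑type aryl carbons (C4a of ring A and C8 of ring D). Such bonds form and break through a benzylic cation, so the union is reversible in acid, the product is as nucleophilic as the arene it came from (oligomers), and ring D offers C6 as well as C8.
- Only C3 can control C4 reliably (attack anti to the C3–O bond, helped by the ester carbonyl). C2 and C3 must be set absolutely by other means, and their cis relation is the less stable one.
- The gallate must sit on O3 of the upper unit while the 3‑OH of the lower unit stays free, so the two secondary alcohols must never be free together.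
- Twelve phenols (two pyrogallol rings) oxidise in air above neutral pH. Base epimerises C2 of a 2,3‑cis flavan with a free 4′‑OH and moves or cleaves the ester. Acid cleaves the interflavan bond. All phenols therefore stay benzylated until a neutral last step.
- The feature used here: C4 is at the oxidation level of an aldehyde carbon carrying two aryl groups. If the C4–C4a bond is opened, ring A becomes a 3,5‑dioxygenated phenoxy group on C2 whose two ortho carbons are equivalent. C4 can therefore come from an acetal carbon that is arylated twice, first by its own tethered ring A (closing ring C) and then by C8 of ring D.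

## Retrosynthesis

**14 ⇒ 13.** The twelve O–benzyl bonds are cut last. Hydrogenolysis is neutral and leaves the ester and the C4–C8 bond alone. 13 is 14 with every phenol benzylated and the lower 3‑OH free.

**13 ⇒ 9 + 11 (through 12).** Both aryl–C4 bonds are cut, C4–C8(ring D) and C4–C4a(ring A), so that C4 becomes the acetal carbon of the open‑chain gallate 9 and ring D comes from tetra‑O‑benzylcatechin 11.
- Cutting only C4–C8 leaves a finished flavan whose C4 must be oxidised afterwards.
- Cutting O1–C2 instead would leave C4 to be set in an open chain with nothing to control it.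
- Cutting both bonds at C4 removes ring C and the C4 stereocentre in one stroke and keeps C3, with its ester, as the controller.
- 9 has no ring C, two stereocentres instead of three, and no interflavan bond.
- The forward reaction must ionise the acetal, close ring C on the tethered ring (4‑ethoxyflavan 12), ionise again, and take C8 of 11 on the β face.

**9 ⇒ 7 + 8.** The ester C–O bond is cut. Alcohol 7 has a single free hydroxyl, so acid 8 can only go to the oxygen that becomes O3. The lower unit is not yet present, so its 3‑OH never needs a protecting group.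

**7 ⇒ 5 + 6.** The O1–C2 bond is cut. Phenol 6 opens the cis‑epoxide 5 at the benzylic carbon with inversion. This is preferred to etherifying a diol, where two secondary hydroxyls would compete. A cis‑epoxide opened with inversion gives exactly the threo arrangement that becomes 2,3‑cis in ring C. The acetal next to the other epoxide carbon deactivates it toward attack.

**5 ⇒ 4.** Both C–O bonds of the epoxide are cut. One enantioselective oxygen transfer to the Z‑alkene 4 sets both stereocentres that become C2 and C3.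

**4 ⇒ 3 ⇒ 2 ⇒ 1.** The Z‑alkene comes from the alkyne 3 by syn‑semihydrogenation. The acetal carbon (future C4) is attached to alkyne 2 as an orthoformate carbon. 2 comes from the commercial aldehyde 1 by one‑carbon homologation. The acetal is inert to every step before the key step and needs no redox adjustment.

**11 ⇒ 10.** Four phenolic O–benzyl bonds are cut; (+)‑catechin 10 supplies both lower stereocentres.

## Roads not taken

**Alternative 1:** cut only C4–C8, with both flavan rings intact (the obvious route).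
- Forward: the commercial tea gallate is perbenzylated, C4 is oxidised with DDQ in the presence of 2‑ethoxyethanol to the 4β‑(2‑ethoxyethyl) ether A1, and A1 is coupled with 11 under TMSOTf.
- It is the shortest route on paper and is kept as the fallback for step 8.
- Its weak points are structural. Eight phenols must be alkylated under base on a 2,3‑cis flavan‑3‑yl ester whose free 4′‑OH allows C2 epimerisation (ring opening to a B‑ring quinone methide) and whose ester can migrate or be lost. C4 must then lose hydride to a quinone in a molecule with eight benzyl ethers and an inductively deactivating acyloxy group next to C4.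
- The chosen plan has C4 at the aldehyde level from the second step and uses no oxidant once the electron‑rich rings are assembled. It sets C2 and C3 by catalyst and SN2 instead of inheriting them, and it is open to variation at ring B, the ester and either enantiomer. Its price is more steps.

**Alternative 2:** cut C4–C8 with inverted polarity.
- Forward: C8 becomes an aryllithium from the 8‑bromide A2 of perbenzylated catechin; it adds to the C4 ketone A3 to give the tertiary carbinol A4, which is then deoxygenated ionically (silane or stannane with acid).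
- Regiochemistry at C8 is fixed and oligomers are excluded.
- However, hydride enters the C4 cation of A4 anti to the C3 substituent, which leaves the aryl group cis to C3–O (4α). That is the wrong epimer for a 2,3‑cis upper unit.
- The aryllithium is incompatible with the gallate, so O3 must be protected and acylated later, and the lower 3‑OH must then be benzylated to tell the two alcohols apart. A3 itself needs the natural flavan and two oxidations.
- In the chosen plan the aryl group enters as the nucleophile on the face left open by the ester, which is present from the start.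

**Alternative 3:** cut C4–C8 and take ring C to the flavylium level.
- Forward: the 3‑O‑galloyl flavylium salt A5 is made by the classical acid‑catalysed aldol condensation/cyclodehydration of an o‑hydroxybenzaldehyde with an ω‑acyloxyacetophenone. C8 of catechin adds to C4 to give the flav‑2‑ene A6, and the enol ester C2=C3 is hydrogenated.
- A5 is achiral and made in one step.
- However, C4 is created on a flat cation by a nucleophile whose stereocentres (ring F) are too remote to choose a face.
- A6 with a free 7‑OH on ring D closes onto C2 to give the doubly linked (A‑type) ketal.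
- Cis‑addition of hydrogen from the face away from the C4 aryl group gives the all‑cis pattern, not 2,3‑cis‑3,4‑trans.
- The chosen plan sets C2 and C3 before the union and lets C3 control C4.

Key step: step 8

## Route

Step 1
Reactants: 1 3,4,5‑tris(benzyloxy)benzaldehyde
Product: 2 5‑ethynyl‑1,2,3‑tris(benzyloxy)benzene
Conditions: Ohira–Bestmann reagent (1.3 equiv), K2CO3 (2 equiv), MeOH/THF, 0 °C → rt
Reagents that add atoms: dimethyl (1‑diazo‑2‑oxopropyl)phosphonate, COP(=O)(OC)C(=[N+]=[N-])C(C)=O
Why: Seyferth–Gilbert homologation in the Ohira–Bestmann form; methanolysis frees the diazomethylphosphonate, which olefinates the aldehyde and loses N2 with 1,2‑shift to the alkyne, and the mild base leaves the benzyl ethers alone.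

Step 2
Reactants: 2 5‑ethynyl‑1,2,3‑tris(benzyloxy)benzene
Product: 3 5‑(3,3‑diethoxyprop‑1‑yn‑1‑yl)‑1,2,3‑tris(benzyloxy)benzene
Conditions: HC(OEt)3 (excess, as solvent), ZnI2 (5 mol %), 135 °C, EtOH distilled off
Reagents that add atoms: triethyl orthoformate, CCOC(OCC)OCC
Why: zinc‑catalysed alkynylation of an orthoester (the zinc acetylide adds to the diethoxycarbenium ion), a known reaction of arylacetylenes; it installs the future C4 at the aldehyde level as a base‑stable acetal.

Step 3
Reactants: 3 5‑(3,3‑diethoxyprop‑1‑yn‑1‑yl)‑1,2,3‑tris(benzyloxy)benzene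
Product: 4 (Z)‑5‑(3,3‑diethoxyprop‑1‑en‑1‑yl)‑1,2,3‑tris(benzyloxy)benzene
Conditions: H2 (1 atm), Lindlar catalyst, quinoline, EtOAc, rt
Reagents that add atoms: none
Why: Lindlar semihydrogenation; syn‑addition of H2 on the poisoned surface gives the Z‑alkene and does not cleave benzyl ethers.

Step 4
Reactants: 4 (Z)‑5‑(3,3‑diethoxyprop‑1‑en‑1‑yl)‑1,2,3‑tris(benzyloxy)benzene
Product: 5 (2S,3S)‑2‑(diethoxymethyl)‑3‑[3,4,5‑tris(benzyloxy)phenyl]oxirane (cis)
Conditions: (S,S)‑Mn(salen)Cl (Jacobsen catalyst, 5 mol %), 4‑phenylpyridine N‑oxide (0.25 equiv), aq NaOCl (pH 11.3), CH2Cl2, 0 °C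
Reagents that add atoms: sodium hypochlorite, [Na+].[O-]Cl
Why: Jacobsen–Katsuki epoxidation, whose best substrates are Z‑aryl alkenes; side‑on approach to the Mn‑oxo species sets both centres (future C2 and C3), the (S,S) catalyst being chosen by analogy with cis‑β‑methylstyrene and cis‑cinnamate esters (benzylic carbon S), and the N‑oxide additive should suppress cis‑to‑trans leakage.

Step 5
Reactants: 5 (2S,3S)‑2‑(diethoxymethyl)‑3‑[3,4,5‑tris(benzyloxy)phenyl]oxirane; 6 3,5‑bis(benzyloxy)phenol
Product: 7 (2S,3R)‑3‑[3,5‑bis(benzyloxy)phenoxy]‑1,1‑diethoxy‑3‑[3,4,5‑tris(benzyloxy)phenyl]propan‑2‑ol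
Conditions: 6 (1.3 equiv), Cs2CO3 (0.3 equiv), DMF, 80 °C
Reagents that add atoms: none
Why: SN2 opening of an aryl epoxide by a phenoxide at the benzylic carbon with inversion (S → R), as in the known phenol openings of aryl glycidols; the two acetal oxygens deactivate the other epoxide carbon, and inversion of the cis‑epoxide gives the threo arrangement that becomes 2,3‑cis.

Step 6
Reactants: 7 (2S,3R)‑3‑[3,5‑bis(benzyloxy)phenoxy]‑1,1‑diethoxy‑3‑[3,4,5‑tris(benzyloxy)phenyl]propan‑2‑ol; 8 3,4,5‑tris(benzyloxy)benzoic acid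
Product: 9 (2S,3R)‑3‑[3,5‑bis(benzyloxy)phenoxy]‑1,1‑diethoxy‑3‑[3,4,5‑tris(benzyloxy)phenyl]propan‑2‑yl 3,4,5‑tris(benzyloxy)benzoate
Conditions: 8 (1.5 equiv), DCC, DMAP (cat.), CH2Cl2, rt
Reagents that add atoms: none
Why: Steglich esterification of the only free hydroxyl; no stereocentre is touched and the gallate is fixed on the future O3 before the lower unit is present.

Step 7
Reactants: 10 (+)‑catechin
Product: 11 5,7,3′,4′‑tetra‑O‑benzyl‑(+)‑catechin
Conditions: BnBr (4.2 equiv), K2CO3 (4.5 equiv), DMF, 0 °C → rt, Ar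
Reagents that add atoms: benzyl bromide, BrCc1ccccc1
Why: Williamson etherification of the four phenols; the aliphatic 3‑OH is not deprotonated by carbonate and stays free, and the 2,3‑trans unit does not epimerise under these conditions.

Step 8
Reactants: 9 (2S,3R)‑3‑[3,5‑bis(benzyloxy)phenoxy]‑1,1‑diethoxy‑3‑[3,4,5‑tris(benzyloxy)phenyl]propan‑2‑yl 3,4,5‑tris(benzyloxy)benzoate; 11 5,7,3′,4′‑tetra‑O‑benzyl‑(+)‑catechin
Product: 13 dodeca‑O‑benzyl epigallocatechin 3‑O‑gallate‑(4β→8)‑catechin (upper 2R,3R,4R; lower 2R,3S), via 4‑ethoxyflavan gallate 12 (not isolated)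
Conditions: 11 (3 equiv), TMSOTf (0.3 equiv), CH2Cl2, −40 → −10 °C; Et3N quench
Reagents that add atoms: none
Why: Proposed new method: the acetal carbon of 9 is arylated twice in one flask, an oxygen analogue of the Pomeranz–Fritsch–Bobbitt sequence (acetal cyclisation onto an arene, then substitution of the benzylic alkoxy group) joined to the known Lewis‑acid coupling of 4‑alkoxyflavan‑3‑yl esters with flavan‑3‑ol nucleophiles. TMSOTf ionises one ethoxy group; the oxocarbenium ion (or the 1,3‑dioxolan‑2‑ylium ion formed with the neighbouring gallate carbonyl) is attacked by the tethered 3,5‑bis(benzyloxy)phenoxy ring at a carbon ortho to the ether oxygen (the two ortho carbons are equivalent and each is ortho/para to all three oxygens), a 6‑exo‑trig Friedel–Crafts closure that forms ring C as the 4‑ethoxyflavan 12. In 12 the new ring A has oxygens ortho and para to C4, so the second ethoxy group ionises to the C4 benzylic cation, which the cis 3‑O‑galloyl carbonyl bridges on the α face. C8 of 11 then attacks the open β face, anti to the C3–O bond, which sets C4 as 4R (3,4‑trans); C2 and C3 come unchanged from 9 because no bond to them is broken. Ring closure by the tethered ring A is preferred over closure by ring B, which would give a five‑membered ring through a less activated carbon. C8 of 11 is preferred over C6 because C6 lies between two benzyloxy groups while C8 lies between one and the ring oxygen. Single arylation is secured by the excess of 11, which is recovered. If 11 intercepts the first cation before ring closure, the same two bonds form in the other order and the sequence converges on 13.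

Step 9
Reactants: 13 dodeca‑O‑benzyl epigallocatechin 3‑O‑gallate‑(4β→8)‑catechin
Product: 14 epigallocatechin 3‑O‑gallate‑(4β→8)‑catechin (target)
Conditions: H2 (1 atm), Pd(OH)2/C, THF/MeOH/H2O, rt
Reagents that add atoms: none
Why: hydrogenolysis of the twelve benzyl ethers over Pearlman's catalyst under neutral conditions, a standard last step for benzylated proanthocyanidin gallates; the ester, the interflavan bond and the ring C–O bonds should survive, and no stereocentre is touched.

## Compound list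

1 | 3,4,5‑tris(benzyloxy)benzaldehyde | O=Cc1cc(OCc2ccccc2)c(OCc2ccccc2)c(OCc2ccccc2)c1 | starting material
2 | 5‑ethynyl‑1,2,3‑tris(benzyloxy)benzene | C#Cc1cc(OCc2ccccc2)c(OCc2ccccc2)c(OCc2ccccc2)c1 | intermediate
3 | 5‑(3,3‑diethoxyprop‑1‑yn‑1‑yl)‑1,2,3‑tris(benzyloxy)benzene | CCOC(OCC)C#Cc1cc(OCc2ccccc2)c(OCc2ccccc2)c(OCc2ccccc2)c1 | intermediate
4 | (Z)‑5‑(3,3‑diethoxyprop‑1‑en‑1‑yl)‑1,2,3‑tris(benzyloxy)benzene | CCOC(OCC)/C=C\c1cc(OCc2ccccc2)c(OCc2ccccc2)c(OCc2ccccc2)c1 | intermediate
5 | (2S,3S)‑2‑(diethoxymethyl)‑3‑[3,4,5‑tris(benzyloxy)phenyl]oxirane | CCOC(OCC)[C@H]1O[C@H]1c1cc(OCc2ccccc2)c(OCc2ccccc2)c(OCc2ccccc2)c1 | intermediate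
6 | 3,5‑bis(benzyloxy)phenol | Oc1cc(OCc2ccccc2)cc(OCc2ccccc2)c1 | starting material
7 | (2S,3R)‑3‑[3,5‑bis(benzyloxy)phenoxy]‑1,1‑diethoxy‑3‑[3,4,5‑tris(benzyloxy)phenyl]propan‑2‑ol | CCOC(OCC)[C@@H](O)[C@H](Oc1cc(OCc2ccccc2)cc(OCc2ccccc2)c1)c1cc(OCc2ccccc2)c(OCc2ccccc2)c(OCc2ccccc2)c1 | intermediate
8 | 3,4,5‑tris(benzyloxy)benzoic acid | OC(=O)c1cc(OCc2ccccc2)c(OCc2ccccc2)c(OCc2ccccc2)c1 | starting material
9 | (2S,3R)‑3‑[3,5‑bis(benzyloxy)phenoxy]‑1,1‑diethoxy‑3‑[3,4,5‑tris(benzyloxy)phenyl]propan‑2‑yl 3,4,5‑tris(benzyloxy)benzoate | CCOC(OCC)[C@@H](OC(=O)c1cc(OCc2ccccc2)c(OCc2ccccc2)c(OCc2ccccc2)c1)[C@H](Oc1cc(OCc2ccccc2)cc(OCc2ccccc2)c1)c1cc(OCc2ccccc2)c(OCc2ccccc2)c(OCc2ccccc2)c1 | intermediate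
10 | (+)‑catechin, (2R,3S) | O[C@H]1Cc2c(O)cc(O)cc2O[C@@H]1c1ccc(O)c(O)c1 | starting material
11 | 5,7,3′,4′‑tetra‑O‑benzyl‑(+)‑catechin | O[C@H]1Cc2c(OCc4ccccc4)cc(OCc4ccccc4)cc2O[C@@H]1c1ccc(OCc4ccccc4)c(OCc4ccccc4)c1 | intermediate
12 | (2R,3R)‑5,7‑bis(benzyloxy)‑4‑ethoxy‑2‑[3,4,5‑tris(benzyloxy)phenyl]chroman‑3‑yl 3,4,5‑tris(benzyloxy)benzoate (2,3‑cis; C4 epimers) | O=C(O[C@@H]1C(OCC)c2c(OCc4ccccc4)cc(OCc4ccccc4)cc2O[C@@H]1c1cc(OCc4ccccc4)c(OCc4ccccc4)c(OCc4ccccc4)c1)c1cc(OCc4ccccc4)c(OCc4ccccc4)c(OCc4ccccc4)c1 | intermediate (not isolated)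
13 | dodeca‑O‑benzyl epigallocatechin 3‑O‑gallate‑(4β→8)‑catechin (upper 2R,3R,4R; lower 2R,3S; lower 3‑OH free) | O=C(O[C@@H]1[C@@H](c2c(OCc4ccccc4)cc(OCc4ccccc4)c3c2O[C@H](c2ccc(OCc4ccccc4)c(OCc4ccccc4)c2)[C@@H](O)C3)c2c(OCc4ccccc4)cc(OCc4ccccc4)cc2O[C@@H]1c1cc(OCc4ccccc4)c(OCc4ccccc4)c(OCc4ccccc4)c1)c1cc(OCc4ccccc4)c(OCc4ccccc4)c(OCc4ccccc4)c1 | intermediate
14 | epigallocatechin 3‑O‑gallate‑(4β→8)‑catechin | O=C(O[C@@H]1[C@@H](c2c(O)cc(O)c3c2O[C@H](c2ccc(O)c(O)c2)[C@@H](O)C3)c2c(O)cc(O)cc2O[C@@H]1c1cc(O)c(O)c(O)c1)c1cc(O)c(O)c(O)c1 | target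

## Step count and risk

Total step count: 9. Longest linear sequence: 8 steps (1 → 2 → 3 → 4 → 5 → 7 → 9 → 13 → 14); step 7 is a one‑step branch.

**Step 8 (key step, proposed new method).**
- What may go wrong:
  - The benzylic C2–O1 aryl ether may ionise, or the first oxocarbenium ion may lose the C3 proton to an enol ether (loss of the C2/C3 configuration), before ring A closes.
  - Cations may attack 13 further (oligomers) or attack C6 of 11.
  - The free 3‑OH of 11 may be O‑alkylated, which should be reversible under the conditions.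
- Fallback (known chemistry): set out from 11 and reach 13 through the preformed natural upper unit. Commercial (−)‑epigallocatechin 3‑O‑gallate F1 is benzylated (BnBr, K2CO3, DMF, low temperature) to octa‑O‑benzyl‑epigallocatechin gallate F2. Benzylic oxidation with DDQ in the presence of 2‑ethoxyethanol gives the 4β‑(2‑ethoxyethyl) ether F3 (the compound A1 of Alternative 1). TMSOTf‑mediated coupling of F3 with excess 11 gives 13, and the route resumes at step 9.

**Step 5.**
- What may go wrong: displacement at the hindered benzylic carbon of the cis‑epoxide may be slow. Unimolecular opening (loss of the inversion and hence of the 2,3‑relationship) or C‑alkylation through an ortho carbon of the ambident phenoxide could then compete.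
- Fallback: change the electrophile to a glycidic ester, whose benzylic carbon is less shielded and whose opening there by heteroatom nucleophiles is well known. Set out from 1:
  - Still–Gennari olefination gives methyl (Z)‑3‑[3,4,5‑tris(benzyloxy)phenyl]prop‑2‑enoate F4.
  - Salen‑Mn epoxidation gives methyl (2S,3S)‑3‑[3,4,5‑tris(benzyloxy)phenyl]oxirane‑2‑carboxylate F5.
  - Opening by 6 at C3 gives methyl (2S,3R)‑3‑[3,5‑bis(benzyloxy)phenoxy]‑2‑hydroxy‑3‑[3,4,5‑tris(benzyloxy)phenyl]propanoate F6.
  - DIBAL at −78 °C gives the hydroxy aldehyde (2S,3R)‑3‑[3,5‑bis(benzyloxy)phenoxy]‑2‑hydroxy‑3‑[3,4,5‑tris(benzyloxy)phenyl]propanal F7.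
  - F7 is acetalised at once (HC(OEt)3, EtOH, PPTS) to 7, where the route resumes at step 6.

**Step 4.**
- What may go wrong: facial selection may be poor on this new substrate, and the stepwise Mn‑oxo pathway may leak from cis to trans with the electron‑rich aryl group.
- Fallback: give up catalyst control and let the enantiopure lower unit act as resolving partner. Set out from 4:
  - Epoxidation with mCPBA/NaHCO3 (stereospecific, cis) gives 5 together with its enantiomer, (2R,3R)‑2‑(diethoxymethyl)‑3‑[3,4,5‑tris(benzyloxy)phenyl]oxirane F8.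
  - Steps 5 and 6 on the racemate give 7 and 9 together with the enantiomeric alcohol F9 and the enantiomeric gallate F10.
  - In step 8, union with 11 turns the enantiomers into diastereomers, 13 and the diastereomeric dimer with a 2S,3S,4S upper unit F11.
  - These are separated by chromatography, and the route resumes at 13.

**Step 2.**
- What may go wrong: at 135 °C with a zinc Lewis acid, benzyl groups may be lost or migrate, or the electron‑rich alkyne may oligomerise before the zinc acetylide is trapped.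
- Fallback: set out from 2. Deprotonation (n‑BuLi, THF, −78 °C) and formylation with DMF give 3‑[3,4,5‑tris(benzyloxy)phenyl]prop‑2‑ynal F12. Acetalisation (HC(OEt)3, EtOH, cat. p‑TsOH, rt) gives 3.

## Further compounds

F1 | step 8 | (−)‑epigallocatechin 3‑O‑gallate | O=C(O[C@@H]1Cc2c(O)cc(O)cc2O[C@@H]1c1cc(O)c(O)c(O)c1)c1cc(O)c(O)c(O)c1
F2 | step 8 | octa‑O‑benzyl‑epigallocatechin gallate | O=C(O[C@@H]1Cc2c(OCc4ccccc4)cc(OCc4ccccc4)cc2O[C@@H]1c1cc(OCc4ccccc4)c(OCc4ccccc4)c(OCc4ccccc4)c1)c1cc(OCc4ccccc4)c(OCc4ccccc4)c(OCc4ccccc4)c1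
F3 | step 8 | octa‑O‑benzyl‑4β‑(2‑ethoxyethoxy)epigallocatechin gallate | O=C(O[C@@H]1[C@@H](OCCOCC)c2c(OCc4ccccc4)cc(OCc4ccccc4)cc2O[C@@H]1c1cc(OCc4ccccc4)c(OCc4ccccc4)c(OCc4ccccc4)c1)c1cc(OCc4ccccc4)c(OCc4ccccc4)c(OCc4ccccc4)c1
F4 | step 5 | methyl (Z)‑3‑[3,4,5‑tris(benzyloxy)phenyl]prop‑2‑enoate | COC(=O)/C=C\c1cc(OCc2ccccc2)c(OCc2ccccc2)c(OCc2ccccc2)c1
F5 | step 5 | methyl (2S,3S)‑3‑[3,4,5‑tris(benzyloxy)phenyl]oxirane‑2‑carboxylate | COC(=O)[C@H]1O[C@H]1c1cc(OCc2ccccc2)c(OCc2ccccc2)c(OCc2ccccc2)c1
F6 | step 5 | methyl (2S,3R)‑3‑[3,5‑bis(benzyloxy)phenoxy]‑2‑hydroxy‑3‑[3,4,5‑tris(benzyloxy)phenyl]propanoate | COC(=O)[C@@H](O)[C@H](Oc1cc(OCc2ccccc2)cc(OCc2ccccc2)c1)c1cc(OCc2ccccc2)c(OCc2ccccc2)c(OCc2ccccc2)c1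
F7 | step 5 | (2S,3R)‑3‑[3,5‑bis(benzyloxy)phenoxy]‑2‑hydroxy‑3‑[3,4,5‑tris(benzyloxy)phenyl]propanal | O=C[C@@H](O)[C@H](Oc1cc(OCc2ccccc2)cc(OCc2ccccc2)c1)c1cc(OCc2ccccc2)c(OCc2ccccc2)c(OCc2ccccc2)c1
F8 | step 4 | (2R,3R)‑2‑(diethoxymethyl)‑3‑[3,4,5‑tris(benzyloxy)phenyl]oxirane | CCOC(OCC)[C@@H]1O[C@@H]1c1cc(OCc2ccccc2)c(OCc2ccccc2)c(OCc2ccccc2)c1
F9 | step 4 | (2R,3S)‑3‑[3,5‑bis(benzyloxy)phenoxy]‑1,1‑diethoxy‑3‑[3,4,5‑tris(benzyloxy)phenyl]propan‑2‑ol | CCOC(OCC)[C@H](O)[C@@H](Oc1cc(OCc2ccccc2)cc(OCc2ccccc2)c1)c1cc(OCc2ccccc2)c(OCc2ccccc2)c(OCc2ccccc2)c1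
F10 | step 4 | (2R,3S)‑3‑[3,5‑bis(benzyloxy)phenoxy]‑1,1‑diethoxy‑3‑[3,4,5‑tris(benzyloxy)phenyl]propan‑2‑yl 3,4,5‑tris(benzyloxy)benzoate | CCOC(OCC)[C@H](OC(=O)c1cc(OCc2ccccc2)c(OCc2ccccc2)c(OCc2ccccc2)c1)[C@@H](Oc1cc(OCc2ccccc2)cc(OCc2ccccc2)c1)c1cc(OCc2ccccc2)c(OCc2ccccc2)c(OCc2ccccc2)c1
F11 | step 4 | diastereomer of 13 with a 2S,3S,4S upper unit (lower 2R,3S) | O=C(O[C@H]1[C@H](c2c(OCc4ccccc4)cc(OCc4ccccc4)c3c2O[C@H](c2ccc(OCc4ccccc4)c(OCc4ccccc4)c2)[C@@H](O)C3)c2c(OCc4ccccc4)cc(OCc4ccccc4)cc2O[C@H]1c1cc(OCc4ccccc4)c(OCc4ccccc4)c(OCc4ccccc4)c1)c1cc(OCc4ccccc4)c(OCc4ccccc4)c(OCc4ccccc4)c1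
F12 | step 2 | 3‑[3,4,5‑tris(benzyloxy)phenyl]prop‑2‑ynal | O=CC#Cc1cc(OCc2ccccc2)c(OCc2ccccc2)c(OCc2ccccc2)c1
A1 | alternative 1 | octa‑O‑benzyl‑4β‑(2‑ethoxyethoxy)epigallocatechin gallate | O=C(O[C@@H]1[C@@H](OCCOCC)c2c(OCc4ccccc4)cc(OCc4ccccc4)cc2O[C@@H]1c1cc(OCc4ccccc4)c(OCc4ccccc4)c(OCc4ccccc4)c1)c1cc(OCc4ccccc4)c(OCc4ccccc4)c(OCc4ccccc4)c1
A2 | alternative 2 | 8‑bromo‑3,5,7,3′,4′‑penta‑O‑benzyl‑(+)‑catechin | Brc1c(OCc4ccccc4)cc(OCc4ccccc4)c2c1O[C@H](c1ccc(OCc4ccccc4)c(OCc4ccccc4)c1)[C@@H](OCc4ccccc4)C2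
A3 | alternative 2 | (2R,3S)‑5,7‑bis(benzyloxy)‑3‑(tert‑butyldimethylsilyloxy)‑2‑[3,4,5‑tris(benzyloxy)phenyl]chroman‑4‑one (2,3‑cis) | CC(C)(C)[Si](C)(C)O[C@@H]1C(=O)c2c(OCc4ccccc4)cc(OCc4ccccc4)cc2O[C@@H]1c1cc(OCc4ccccc4)c(OCc4ccccc4)c(OCc4ccccc4)c1
A4 | alternative 2 | tertiary C4 carbinol from addition of the aryllithium of A2 to A3 (C4 configuration open) | CC(C)(C)[Si](C)(C)O[C@@H]1C(O)(c2c(OCc4ccccc4)cc(OCc4ccccc4)c3c2O[C@H](c2ccc(OCc4ccccc4)c(OCc4ccccc4)c2)[C@@H](OCc4ccccc4)C3)c2c(OCc4ccccc4)cc(OCc4ccccc4)cc2O[C@@H]1c1cc(OCc4ccccc4)c(OCc4ccccc4)c(OCc4ccccc4)c1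
A5 | alternative 3 | 3‑O‑galloyl‑5,7,3′,4′,5′‑pentahydroxyflavylium chloride | Oc1cc(O)c2cc(OC(=O)c3cc(O)c(O)c(O)c3)c(-c3cc(O)c(O)c(O)c3)[o+]c2c1.[Cl-]
A6 | alternative 3 | 4‑(catechin‑8‑yl)‑3‑galloyloxyflav‑2‑ene (C4 configuration open) | Oc1cc(O)c2c(c1)OC(c1cc(O)c(O)c(O)c1)=C(OC(=O)c1cc(O)c(O)c(O)c1)C2c1c(O)cc(O)c2c1O[C@H](c1ccc(O)c(O)c1)[C@@H](O)C2
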